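A first end group can meet a second end group or a link, and this flask turns on how those two meetings compare in speed.

first end groups 1.5 M; second end groups 0.980 equiv; time 5.0 d

    links + released group → side product B (k1 = 0.017 L mol⁻¹ min⁻¹)
    first end groups + second end groups → links + released group (k2 = 0.038 L mol⁻¹ min⁻¹)
    first end groups + links → side product A (k3 = 0.011 L mol⁻¹ min⁻¹)

- a species is counted by the first end groups in it: one side product A counts as two
- the reaction counts as stopped when no species that holds the first end groups changes by six tenths of a point or more over the second half of the time
- run time (flask): 5.0 d

* which holds at 5.0 d: what has brought the reaction to rest, or that it has not come to rest (it is still moving / all of the first end groups has reacted / the second end groups has run out first / forward and back rates have come level)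
* conversion of first end groups at 5.0 d
* amount of side product B at 5.0 d, in percent of the first end groups charged

We call the meeting of the two end groups coupling and the meeting of a first end group with a link capping, and we turn both constants into times at the charged amounts. A first end group has a half-life of 0.21 h against coupling, and a link has 0.70 h against capping, both short against 5.0 d. The first time divided by the second gives the competition ratio, 29.5%, a selectivity factor taken at the charges.

Two extremes bound the flask. With capping far slower than coupling, links meet the released group instead, side product B reaches 98.0%, and the second end groups are the limiting reagent. With capping far faster, side product A takes the whole charge of first end groups and side product B gets none.

Between them, each side product A spends two first end groups but one second end group. The first end groups therefore run out first once side product A holds more than 4.00% of the charge. We assume that, while first end groups are being spent, c(links)/c(second end groups) averages 0.5 of the charged ratio of first to second end groups; this is an assumption, not a result. Side product A counts double, which cancels that factor, so its share should be near the ratio. This share lies well above the limit, so we expect the first end groups to run out, with side product B near 70.5% and 13.0% of the second end groups left.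

The forecast gives all of the first end groups has reacted, 100% and 67%, a lower side product B than ours, holding that “the second end groups end up in excess and the first end groups run out”.

The flask gives all of the first end groups has reacted, with conversion 100%, side product B 67.8%, side product A 32.2% against the ratio of 29.5%, and 14% of the second end groups left. The neighbouring flask, with 1.70 equiv of second end groups, has the ratio 17.0%, so we reckon side product B at 83.0% and 46.2% of its second end groups left. That flask holds side product A 17.5%, side product B 82.5%, and 46% of its second end groups.

All constants are made up; the flask was simulated.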